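## The problem

Target 20 is an open-chain bis(bibenzyl): rings A and B and rings C and D are joined by CH2CH2 bridges, and rings B and C by a diaryl ether oxygen on C3 of ring B, next to the ring B hydroxyl on C4. The molecule has no stereocentre, so nothing has to be set or relayed, and any centre that appears on the way is transient. Ring A carries the only methyl ether, on C3, while ring B (C4) and ring D (C2 and C5) carry free phenols, so the methyl group must either be placed selectively among four oxygens or be built in. The diaryl ether has to be formed at an electron-rich ring B carbon flanked by an oxygen substituent. The ring D hydroquinone oxidises readily to the quinone and has to stay masked until the last step. The methyl ether rules out Lewis acid dealkylation as a deprotection, and any halogen that marks the ether site rules out metal-catalysed hydrogenation before it is used. The enabling feature is ring A itself: C1 bears the bridge, C3 the oxygen, and C2, C4, C5 and C6 only hydrogen. This is the pattern obtained when the C2–C3–C4 unit of an acetoacetate, with its oxygen on C3, is annulated onto a 2-alkenal whose β-carbon becomes C1.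

## Retrosynthesis

**20 from 19.** No skeletal bond is cut. The three phenols of 20 are carried as benzyl ethers and the C–D bridge as an alkyne, which leads back to 19. This exposes the hydroquinone only once, under reducing conditions, and the methyl ether never competes with another alkyl ether that must be removed. The forward step must saturate a diarylalkyne and cleave three benzylic C–O bonds while leaving the diaryl ether and the methyl ether intact.

**19 from 13 and 18.** The bond from C3 of ring B to the ether oxygen is cut, giving aryl bromide 13 and phenol 18. Cutting the oxygen–ring C bond instead would need a ring B phenol carried through the whole ring A sequence under a group orthogonal to benzyl, plus an activated ring C electrophile still to be elaborated. Bromine is inert to every step planned for ring A, and the two halves are of similar size. The forward reaction is a copper-mediated C–O coupling at an electron-rich bromide ortho to a benzyloxy group.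

**13 from 12, and 12 from 10.** In 13 the O–CH3 bond and the aromaticity of ring A are removed together. 13 is the product of an oxidative aromatisation of cyclohexenone 12 in which the solvent alcohol supplies the methyl group. Compared with methylating a phenol, this installs the single methyl ether in the event that creates the arene, when no other free oxygen is present. 12 is the decarboxylation product of keto ester 10, through acid 11. The forward steps are ester hydrolysis with decarboxylation, and a dehydrogenation that must spare the benzyl ether and the bromide.

**10 from 6 and 7 (key disconnection).** Ring A is opened at C1–C2 and C4–C5 in arene numbering (C6–C1 and C3=C4 in the numbering of 10). Enal 6 supplies C5, C6 and C1 with the bridge. Acetoacetate 7 supplies C2, C3 with its oxygen, and C4. Buying ring A as a ready-made methoxyarene is shorter (see Alternative 1). The annulation has other merits: it follows the way such bibenzyl rings arise in nature, it fixes the meta relation by connectivity, and it makes ring A from a commodity C4 unit. The precursors are an acyclic aldehyde and 7. The forward reaction must add 7 to 6 in the 1,4 sense and then close by aldol condensation, through 8 and 9.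

**6 from 5, 4, 2 and 1.** The C2=C3 bond of 6 is cut by a Wittig disconnection to aldehyde 5. 5 is the conjugate reduction product of cinnamaldehyde 4. The C=C bond of 4 is cut the same way to benzaldehyde 2 (through acetal 3), the benzyl ether of 1. Two two-carbon olefinations around one chemoselective reduction avoid ester-level intermediates. They also avoid any hydride or metal-catalysed hydrogenation step that could touch the bromide or the benzyl ether.

**18 from 16 and 17; 16 from 15 and 14.** The bond between ring C and the alkyne is cut (Sonogashira) into alkyne 16 and iodophenol 17. 16 comes from aldehyde 15 by one-carbon homologation, and 15 from 14 by double benzylation. An olefination route to this bridge would need a phosphonium salt, more steps, and an ylide reaction beside a free phenol. The alkyne is a single isomer and costs nothing extra, since the last step reduces it. The ortho oxygen of ring D is benzylated before the alkyne exists, so it cannot close onto the triple bond.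

## Roads not taken

**Alternative 1:** Both aryl–alkyne bonds of an A–B acetylene bridge are cut.
- **Forward key step.** In one pot, Sonogashira coupling of 3-iodoanisole A2 with propiolic acid A3 over PdCl2(PPh3)2 gives 3-(3-methoxyphenyl)prop-2-ynoic acid A5. Decarboxylative coupling of A5 with aryl bromide A4, which already holds the diaryl ether and the benzylated C–D part, gives diarylacetylene A1. One hydrogenation then finishes 20.
- **Merits.** It is fully convergent. The methyl ether is bought with A2, and the two-carbon bridge with A3. No ring is built. The endgame is the same single hydrogenation.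
- **Weak points.** A4 needs a ring B unit with two sites that stay distinguishable while the diaryl ether is made next to one of them. The decarboxylative coupling runs hot on a bromide para to a benzyloxy group, where oxidative addition is slow. The symmetrical diarylalkyne that arises when A5 couples with a second molecule of A2 is the usual by-product, so A3 has to be consumed cleanly before A4 is brought in.
- **Comparison.** On step count and convergence this road is at least as good as the chosen plan, and probably shorter. The chosen plan uses the ring B halogen only once, needs no doubly differentiated ring B piece, and builds ring A from 7 with the O-methyl group delivered by the aromatising alcohol. Ring A ether or isotope variants then come from the same route.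

**Alternative 2:** The bond from the bridge carbon to ring D is cut, together with a temporary benzylic C–O bond.
- **Forward key step.** Lewis acid-promoted (for example BF3·OEt2) formal [3+2] cycloaddition of 1,4-benzoquinone A7 with 4-aryloxystyrene A8 gives racemic 2-aryl-2,3-dihydrobenzofuran-5-ol A6. Hydrogenolysis opens its benzylic C–O bond to the hydroquinone of 20.
- **Merits.** Ring D arrives with both oxygens from a cheap quinone and needs no protecting groups.
- **Weak points.** The cycloaddition is dependable for strongly donor-substituted styrenes and activated quinones. With the parent quinone A7 and the modest aryloxy donor of A8, cationic styrene oligomerisation and redox exchange between A6 and A7 compete. The benzylic C–O bond of A6 cleaves more slowly than an O-benzyl group. A8 still contains the whole A–B part and the diaryl ether, so none of the main difficulties is removed.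
- **Comparison.** It would save one or two steps in the C–D branch and all ring D protection, which is a real advantage. The chosen plan sets three routine steps to 18 against a cycloaddition of uncertain scope placed late on the most valuable intermediate.

**Alternative 3:** Ring B is cut at C2–C3 and C5–C6.
- **Forward key step.** Michael addition of methyl 2-aryloxyacetoacetate A10 to 2-substituted acrolein A11, then aldol condensation, gives cyclohexenone A9. Ester removal and dehydrogenation would then give the ring B phenol.
- **Merits.** The diaryl ether oxygen is attached at an sp3 carbon by simple alkylation chemistry, so no copper coupling is needed. The ring B hydroxyl emerges free from the ketone.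
- **Weak points.** A11 is an α-branched, polymerisation-prone acceptor. A9 has a quaternary, non-enolisable β-keto ester that is open to retro-Claisen cleavage during ester removal. The final dehydrogenation has to be done on an α-aryloxy ketone beside three electron-rich rings. Ring A and its methyl ether must still be bought and built into A11.
- **Comparison.** Avoiding the Ullmann step is a genuine gain over the chosen plan. The chosen plan sets against it an annulation with no quaternary centre, a decarboxylation of an ordinary enolisable keto ester, and an aromatisation on a ring with no heteroatom at the α-carbon.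

Key step: step 5

Remark: 20 is achiral. The stereocentres of 8 to 12 are transient and are erased in step 7, so these compounds are written without configuration, as stereoisomer mixtures.

## Route

Step 1
Reactants: 1 3-bromo-4-hydroxybenzaldehyde
Product: 2 4-(benzyloxy)-3-bromobenzaldehyde
Conditions: BnBr, K2CO3, DMF, rt to 50 °C
Reagents that add atoms: benzyl bromide, BrCc1ccccc1
Why: Williamson ether synthesis on an acidic phenol (para-formyl, ortho-bromo). Benzyl is chosen because all three phenol protecting groups are to fall together in step 12.

Step 2
Reactants: 2 4-(benzyloxy)-3-bromobenzaldehyde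
Product: 4 (E)-3-[4-(benzyloxy)-3-bromophenyl]prop-2-enal, via alkenyl dioxolane 3 (not isolated)
Conditions: (1,3-dioxolan-2-ylmethyl)triphenylphosphonium bromide, KOt-Bu, THF, 0 °C to rt; then 1 M HCl, THF, rt
Reagents that add atoms: (1,3-dioxolan-2-ylmethyl)triphenylphosphonium bromide, [Br-].C(C1OCCO1)[P+](c1ccccc1)(c1ccccc1)c1ccccc1; water, O
Why: Wittig olefination with an acetal-masked formylmethyl ylide gives a clean two-carbon extension of an aryl aldehyde without the second homologation a free formyl ylide can cause. Dilute acid unmasks the aldehyde and equilibrates the alkene to the E isomer.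

Step 3
Reactants: 4 (E)-3-[4-(benzyloxy)-3-bromophenyl]prop-2-enal
Product: 5 3-[4-(benzyloxy)-3-bromophenyl]propanal
Conditions: diethyl 2,6-dimethyl-1,4-dihydropyridine-3,5-dicarboxylate (1.1 equiv), dibenzylammonium trifluoroacetate (5 mol%), THF, rt
Reagents that add atoms: none
Why: Iminium-catalysed transfer hydrogenation (organocatalytic conjugate reduction). The dihydropyridine delivers hydride only to the β-carbon of the iminium ion, so the aldehyde, aryl bromide and benzyl ether are untouched where a metal-catalysed hydrogenation would not be selective.

Step 4
Reactants: 5 3-[4-(benzyloxy)-3-bromophenyl]propanal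
Product: 6 (E)-5-[4-(benzyloxy)-3-bromophenyl]pent-2-enal
Conditions: Ph3P=CHCHO (1.05 equiv), toluene, 80 °C
Reagents that add atoms: (triphenylphosphoranylidene)acetaldehyde, O=CC=P(c1ccccc1)(c1ccccc1)c1ccccc1
Why: Wittig reaction of a stabilised ylide, E-selective. The saturated aldehyde 5 is more electrophilic than the conjugated product, so one equivalent of ylide should stop at the enal.

Step 5
Reactants: 6 (E)-5-[4-(benzyloxy)-3-bromophenyl]pent-2-enal; 7 ethyl acetoacetate
Product: 10 ethyl 6-{2-[4-(benzyloxy)-3-bromophenyl]ethyl}-2-oxocyclohex-3-ene-1-carboxylate (mixture of C1 epimers), via Michael adduct 8 (not isolated), via aldol 9 (not isolated)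
Conditions: 7 (1.3 equiv), (S)-2-[diphenyl(trimethylsilyloxy)methyl]pyrrolidine (10 mol%; the antipode or racemate serves equally), PhCO2H (10 mol%), toluene, rt; then TsOH·H2O (20 mol%), toluene, 70 °C
Reagents that add atoms: none
Why: The secondary amine condenses with 6 to an (E)-iminium ion, the enol of 7 adds through its central carbon to the β-carbon (Michael addition, bond C1–C2 of ring A), and hydrolysis releases the amine and adduct 8. With TsOH the methyl ketone of 8 enolises and attacks the aldehyde in a 6-(enolexo)-exo-trig aldol closure (bond C4–C5) to 9, which dehydrates to the conjugated enone 10. The closest known reaction type is the amine-catalysed domino Michael–aldol condensation of acetoacetates with 2-alkenals, the established entry to 6-substituted 2-oxocyclohex-3-enecarboxylates and 5-substituted cyclohexenones. C6 is set in the Michael step, where the diphenyl(silyloxy)methyl group of the catalyst shields one face of the iminium ion; C1 is epimerisable through the enol and should settle mainly trans to the C6 side chain; the carbinol centre of 9 is lost on dehydration. None of these centres needs control, because steps 6 and 7 erase them. The step needs 1,4- and not 1,2-addition (a Knoevenagel condensation would lead on to a 2H-pyran): iminium activation makes the β-carbon the electrophilic site, and the bulky amine does not form an enaminone with 7. Only one six-membered aldol mode exists in 8 (the other closures would give four-membered rings), so the 1,3 relation of side chain and oxygen is fixed by connectivity. The aryl bromide and the benzyl ether are spectators.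

Step 6
Reactants: 10 ethyl 6-{2-[4-(benzyloxy)-3-bromophenyl]ethyl}-2-oxocyclohex-3-ene-1-carboxylate
Product: 12 5-{2-[4-(benzyloxy)-3-bromophenyl]ethyl}cyclohex-2-en-1-one, via keto acid 11 (not isolated)
Conditions: 1 M NaOH, EtOH, rt; then 2 M HCl, 60 °C
Reagents that add atoms: none
Why: Saponification of the β-keto ester and thermal decarboxylation of the β-keto acid through its cyclic six-membered transition state (acetoacetic ester cleavage). The enol that results ketonises to the conjugated 5-substituted cyclohex-2-enone.

Step 7
Reactants: 12 5-{2-[4-(benzyloxy)-3-bromophenyl]ethyl}cyclohex-2-en-1-one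
Product: 13 1-(benzyloxy)-2-bromo-4-[2-(3-methoxyphenyl)ethyl]benzene
Conditions: I2 (2 equiv), MeOH, reflux
Reagents that add atoms: methanol, CO
Why: Iodine–methanol oxidative aromatisation of a cyclohexenone. The HI formed in situ converts the enone into its methoxy diene, and iodination followed by loss of HI gives the aryl methyl ether. The ketone carbon becomes C3 of ring A and the side-chain carbon C1, so the meta pattern follows from 12 and the last stereocentre disappears.

Step 8
Reactants: 14 2,5-dihydroxybenzaldehyde
Product: 15 2,5-bis(benzyloxy)benzaldehyde
Conditions: BnBr (2.5 equiv), K2CO3, DMF, 60 °C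
Reagents that add atoms: benzyl bromide, BrCc1ccccc1
Why: Double Williamson ether synthesis. Warming is needed for the hydroxyl that is hydrogen-bonded to the formyl group.

Step 9
Reactants: 15 2,5-bis(benzyloxy)benzaldehyde
Product: 16 1,4-bis(benzyloxy)-2-ethynylbenzene
Conditions: dimethyl (1-diazo-2-oxopropyl)phosphonate, K2CO3, MeOH/THF, rt
Reagents that add atoms: dimethyl (1-diazo-2-oxopropyl)phosphonate, COP(=O)(OC)C(=[N+]=[N-])C(C)=O
Why: Seyferth–Gilbert homologation in the Ohira–Bestmann variant. Methanolysis releases the diazomethylphosphonate anion, olefination gives a diazoalkene, and loss of N2 with 1,2-hydrogen shift gives the terminal alkyne. The mild carbonate conditions leave the benzyl ethers alone.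

Step 10
Reactants: 16 1,4-bis(benzyloxy)-2-ethynylbenzene; 17 4-iodophenol
Product: 18 4-{[2,5-bis(benzyloxy)phenyl]ethynyl}phenol
Conditions: PdCl2(PPh3)2 (2 mol%), CuI (4 mol%), Et3N, THF, rt, argon
Reagents that add atoms: none
Why: Sonogashira coupling. The aryl iodide reacts at room temperature and the free para-hydroxyl is tolerated. The oxygen ortho to the alkyne is benzylated and cannot cyclise to a benzofuran.

Step 11
Reactants: 13 1-(benzyloxy)-2-bromo-4-[2-(3-methoxyphenyl)ethyl]benzene; 18 4-{[2,5-bis(benzyloxy)phenyl]ethynyl}phenol
Product: 19 1-(benzyloxy)-2-(4-{[2,5-bis(benzyloxy)phenyl]ethynyl}phenoxy)-4-[2-(3-methoxyphenyl)ethyl]benzene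
Conditions: CuI (10 mol%), N,N-dimethylglycine hydrochloride (30 mol%), Cs2CO3 (2 equiv), 1,4-dioxane, 100 °C, argon
Reagents that add atoms: none
Why: Ullmann-type diaryl ether synthesis. The amino acid ligand on monovalent copper allows coupling of electron-rich, ortho-alkoxy aryl bromides with phenols near 100 °C. The internal alkyne, the benzyl ethers and the methyl ether are inert under these conditions.

Step 12
Reactants: 19 1-(benzyloxy)-2-(4-{[2,5-bis(benzyloxy)phenyl]ethynyl}phenoxy)-4-[2-(3-methoxyphenyl)ethyl]benzene
Product: 20 2-[2-(4-{2-hydroxy-5-[2-(3-methoxyphenyl)ethyl]phenoxy}phenyl)ethyl]benzene-1,4-diol (target)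
Conditions: H2 (1 atm), 10% Pd/C, EtOAc/MeOH, rt; work-up under argon
Reagents that add atoms: none
Why: Heterogeneous catalytic hydrogenation saturates the diarylalkyne to the CH2CH2 bridge and hydrogenolyses the three benzyl ethers in one operation. Diaryl ether and aryl methyl ether bonds are stable under these conditions, and the hydroquinone is formed under reducing conditions.

## Compound list

1 | 3-bromo-4-hydroxybenzaldehyde | O=Cc1ccc(O)c(Br)c1 | starting material
2 | 4-(benzyloxy)-3-bromobenzaldehyde | O=Cc1ccc(OCc2ccccc2)c(Br)c1 | intermediate
3 | 2-{2-[4-(benzyloxy)-3-bromophenyl]ethenyl}-1,3-dioxolane (E/Z mixture) | Brc1cc(C=CC2OCCO2)ccc1OCc1ccccc1 | intermediate (not isolated)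
4 | (E)-3-[4-(benzyloxy)-3-bromophenyl]prop-2-enal | O=C/C=C/c1ccc(OCc2ccccc2)c(Br)c1 | intermediate
5 | 3-[4-(benzyloxy)-3-bromophenyl]propanal | O=CCCc1ccc(OCc2ccccc2)c(Br)c1 | intermediate
6 | (E)-5-[4-(benzyloxy)-3-bromophenyl]pent-2-enal | O=C/C=C/CCc1ccc(OCc2ccccc2)c(Br)c1 | intermediate
7 | ethyl acetoacetate (ethyl 3-oxobutanoate) | CCOC(=O)CC(C)=O | starting material
8 | ethyl 2-acetyl-5-[4-(benzyloxy)-3-bromophenyl]-3-(2-oxoethyl)pentanoate (stereoisomer mixture) | CCOC(=O)C(C(C)=O)C(CC=O)CCc1ccc(OCc2ccccc2)c(Br)c1 | intermediate (not isolated)
9 | ethyl 6-{2-[4-(benzyloxy)-3-bromophenyl]ethyl}-4-hydroxy-2-oxocyclohexane-1-carboxylate (stereoisomer mixture) | CCOC(=O)C1C(=O)CC(O)CC1CCc1ccc(OCc2ccccc2)c(Br)c1 | intermediate (not isolated)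
10 | ethyl 6-{2-[4-(benzyloxy)-3-bromophenyl]ethyl}-2-oxocyclohex-3-ene-1-carboxylate (mixture of C1 epimers, partly enolised; configuration at C6 not assigned) | CCOC(=O)C1C(=O)C=CCC1CCc1ccc(OCc2ccccc2)c(Br)c1 | intermediate
11 | 6-{2-[4-(benzyloxy)-3-bromophenyl]ethyl}-2-oxocyclohex-3-ene-1-carboxylic acid (stereoisomer mixture) | OC(=O)C1C(=O)C=CCC1CCc1ccc(OCc2ccccc2)c(Br)c1 | intermediate (not isolated)
12 | 5-{2-[4-(benzyloxy)-3-bromophenyl]ethyl}cyclohex-2-en-1-one (configuration at C5 not assigned) | O=C1C=CCC(CCc2ccc(OCc3ccccc3)c(Br)c2)C1 | intermediate
13 | 1-(benzyloxy)-2-bromo-4-[2-(3-methoxyphenyl)ethyl]benzene | COc1cccc(CCc2ccc(OCc3ccccc3)c(Br)c2)c1 | intermediate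
14 | 2,5-dihydroxybenzaldehyde | O=Cc1cc(O)ccc1O | starting material
15 | 2,5-bis(benzyloxy)benzaldehyde | O=Cc1cc(OCc2ccccc2)ccc1OCc1ccccc1 | intermediate
16 | 1,4-bis(benzyloxy)-2-ethynylbenzene | C#Cc1cc(OCc2ccccc2)ccc1OCc1ccccc1 | intermediate
17 | 4-iodophenol | Oc1ccc(I)cc1 | starting material
18 | 4-{[2,5-bis(benzyloxy)phenyl]ethynyl}phenol | Oc1ccc(C#Cc2cc(OCc3ccccc3)ccc2OCc2ccccc2)cc1 | intermediate
19 | 1-(benzyloxy)-2-(4-{[2,5-bis(benzyloxy)phenyl]ethynyl}phenoxy)-4-[2-(3-methoxyphenyl)ethyl]benzene | COc1cccc(CCc2ccc(OCc3ccccc3)c(Oc3ccc(C#Cc4cc(OCc5ccccc5)ccc4OCc4ccccc4)cc3)c2)c1 | intermediate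
20 | 2-[2-(4-{2-hydroxy-5-[2-(3-methoxyphenyl)ethyl]phenoxy}phenyl)ethyl]benzene-1,4-diol | COc1cccc(CCc2ccc(O)c(Oc3ccc(CCc4cc(O)ccc4O)cc3)c2)c1 | target

## Step count and risk

Total step count: 12. Longest linear sequence: 9 steps (steps 1 to 7, 11 and 12, from 1). The second branch runs through steps 8 to 10 and joins at step 11.

Least certain steps:

**Step 5 (key step).** The likely failures are 1,2-addition of 7 (Knoevenagel condensation followed by oxa-electrocyclisation), a second Michael addition of 8 or 10 to another iminium ion, and incomplete dehydration of 9. The cause is that 6 is an enolisable β-alkyl enal and 7 has two nucleophilic positions. Fallback: setting out from 6, reaction with ethyl 3-oxo-4-(triphenylphosphoranylidene)butanoate and catalytic NaH in THF. The keto ester carbon adds in the Michael sense, and the ylide carbon then closes the ring by intramolecular Wittig olefination at the aldehyde. The C3=C4 double bond is therefore formed without an aldol or dehydration, and the route is rejoined at 10. No compound outside the list is made on this way, which is entered as F0.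

**Step 7.** The HI released at reflux may cause loss of the benzyl protecting group or ring iodination of the electron-rich arenes, or the oxidation may stall at the methoxy diene stage. Fallback: setting out from 12, kinetic deprotonation at C6 with LiN(i-Pr)2 in THF at −78 °C and trapping with PhSeCl gives 5-{2-[4-(benzyloxy)-3-bromophenyl]ethyl}-6-(phenylselanyl)cyclohex-2-en-1-one F1. Oxidation with H2O2 and pyridine in CH2Cl2 brings about selenoxide syn-elimination and tautomerisation to 3-{2-[4-(benzyloxy)-3-bromophenyl]ethyl}phenol F2. Methylation of this sole free hydroxyl with MeI and K2CO3 in acetone rejoins the route at 13.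

**Step 11.** Slow oxidative addition at the electron-rich, ortho-benzyloxy bromide may leave the coupling incomplete and let protodebromination compete. Addition of the phenoxide across the alkyne is a lesser concern. Fallback: setting out from 13, bromine–lithium exchange with n-BuLi in THF at −78 °C in the presence of B(Oi-Pr)3, then acidic work-up, gives {2-(benzyloxy)-5-[2-(3-methoxyphenyl)ethyl]phenyl}boronic acid F3. Chan–Lam coupling of F3 with 18 (Cu(OAc)2 as the divalent copper source, pyridine, 4 Å molecular sieves, CH2Cl2, air, rt) reverses the polarity of the aryl partner and rejoins the route at 19.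

**Step 6.** Hydroxide may open the ring by retro-Claisen cleavage, or add to or shift the enone double bond, before the ester is hydrolysed, because the keto ester enolate resists saponification. Fallback: setting out from 6, the annulation of step 5 is run with tert-butyl acetoacetate in place of 7. The TsOH treatment in toluene at 80 °C then forms tert-butyl 6-{2-[4-(benzyloxy)-3-bromophenyl]ethyl}-2-oxocyclohex-3-ene-1-carboxylate F4 (not isolated) and cleaves it by acidolysis and decarboxylation in the same pot. The route is rejoined at 12 with no basic step.

## Further compounds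

F0 | step 5 | none | none
F1 | step 7 | 5-{2-[4-(benzyloxy)-3-bromophenyl]ethyl}-6-(phenylselanyl)cyclohex-2-en-1-one (stereoisomer mixture) | O=C1C=CCC(CCc2ccc(OCc3ccccc3)c(Br)c2)C1[Se]c1ccccc1
F2 | step 7 | 3-{2-[4-(benzyloxy)-3-bromophenyl]ethyl}phenol | Oc1cccc(CCc2ccc(OCc3ccccc3)c(Br)c2)c1
F3 | step 11 | {2-(benzyloxy)-5-[2-(3-methoxyphenyl)ethyl]phenyl}boronic acid | COc1cccc(CCc2ccc(OCc3ccccc3)c(B(O)O)c2)c1
F4 | step 6 | tert-butyl 6-{2-[4-(benzyloxy)-3-bromophenyl]ethyl}-2-oxocyclohex-3-ene-1-carboxylate (stereoisomer mixture) | CC(C)(C)OC(=O)C1C(=O)C=CCC1CCc1ccc(OCc2ccccc2)c(Br)c1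
A1 | alternative 1 | 1-(benzyloxy)-2-{4-[2-(2,5-bis(benzyloxy)phenyl)ethyl]phenoxy}-4-[(3-methoxyphenyl)ethynyl]benzene | COc1cccc(C#Cc2ccc(OCc3ccccc3)c(Oc3ccc(CCc4cc(OCc5ccccc5)ccc4OCc4ccccc4)cc3)c2)c1
A2 | alternative 1 | 3-iodoanisole | COc1cccc(I)c1
A3 | alternative 1 | propiolic acid | OC(=O)C#C
A4 | alternative 1 | 1-(benzyloxy)-4-bromo-2-{4-[2-(2,5-bis(benzyloxy)phenyl)ethyl]phenoxy}benzene | Brc1ccc(OCc2ccccc2)c(Oc2ccc(CCc3cc(OCc4ccccc4)ccc3OCc3ccccc3)cc2)c1
A5 | alternative 1 | 3-(3-methoxyphenyl)prop-2-ynoic acid | COc1cccc(C#CC(O)=O)c1
A6 | alternative 2 | 2-(4-{2-(benzyloxy)-5-[2-(3-methoxyphenyl)ethyl]phenoxy}phenyl)-2,3-dihydro-1-benzofuran-5-ol (racemic) | COc1cccc(CCc2ccc(OCc3ccccc3)c(Oc3ccc(C4Cc5cc(O)ccc5O4)cc3)c2)c1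
A7 | alternative 2 | 1,4-benzoquinone | O=C1C=CC(=O)C=C1
A8 | alternative 2 | 1-(benzyloxy)-2-(4-ethenylphenoxy)-4-[2-(3-methoxyphenyl)ethyl]benzene | COc1cccc(CCc2ccc(OCc3ccccc3)c(Oc3ccc(C=C)cc3)c2)c1
A9 | alternative 3 | methyl 1-{4-[2-(2,5-bis(benzyloxy)phenyl)ethyl]phenoxy}-5-[2-(3-methoxyphenyl)ethyl]-2-oxocyclohex-3-ene-1-carboxylate (diastereomer mixture) | COC(=O)C1(Oc2ccc(CCc3cc(OCc4ccccc4)ccc3OCc3ccccc3)cc2)CC(CCc2cccc(OC)c2)C=CC1=O
A10 | alternative 3 | methyl 2-{4-[2-(2,5-bis(benzyloxy)phenyl)ethyl]phenoxy}-3-oxobutanoate | COC(=O)C(Oc1ccc(CCc2cc(OCc3ccccc3)ccc2OCc2ccccc2)cc1)C(C)=O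
A11 | alternative 3 | 4-(3-methoxyphenyl)-2-methylidenebutanal | COc1cccc(CCC(=C)C=O)c1
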